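A racemate charged in equal parts cannot keep an excess of J over Z without exchange once G and D are both used up, for J and Z then equal their equal charges. An excess without exchange therefore belongs to a flask part-way through.

in all of them: G 0.20 M; D 0.20 M

| run | X | E | remark | time |
|---|---|---|---|---|
| north-west | 1.7 equiv | 3.8 mol% | run made earlier |  |
| north | 3.8 equiv | 3.8 mol% | run made earlier |  |
| north-east | 2.5 equiv | 5.7 mol% | run made earlier |  |
| flask | 2.50 equiv | 3.8 mol% |  | 3.0 h |

| run | time / min | J / % | Z / % |
|---|---|---|---|
| north-west | 10.0 | 4.2 | 0.6 |
| north-west | 25.0 | 10.7 | 3.9 |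
| north-west | 50.0 | 17.5 | 6.1 |
| north-west | 80.0 | 22.0 | 8.7 |
| north-west | 120 | 26.7 | 11.4 |
| north | 8.00 | 9.7 | 2.7 |
| north | 15.0 | 14.5 | 5.2 |
| north | 30.0 | 23.7 | 9.5 |
| north | 60.0 | 33.2 | 16.1 |
| north | 120 | 42.2 | 22.5 |
| north-east | 10.0 | 7.4 | 2.6 |
| north-east | 25.0 | 15.0 | 6.3 |
| north-east | 50.0 | 23.3 | 9.3 |
| north-east | 80.0 | 29.1 | 13.0 |
| north-east | 120 | 34.1 | 15.2 |

(readings scatter by 0.5 percentage points)

- X is single-handed; G and D are mirror images of each other, charged as a racemate, each of them at the stated concentration
- the analysis behind the earlier runs scatters by 0.5 percentage points, standard deviation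
- steps thought possible: X + G -> J; X + D -> Z; G + E <-> D + E; X -> L; 2 E <-> Q
- an excess is the difference of the two amounts in percent of their sum
- an excess is below zero if the other one leads
- the handed part of X does not stay in what it makes, so the products of the two hands are mirror images too

1. J and Z together, in percent of the G and D charged together, at 3.0 h
2. excess of J over Z in the product at 3.0 h
3. whether the exchange between G and D keeps pace with the reaction: how far the product's excess at 3.0 h gets from its value without exchange to its value with instant exchange (above 80% keeps pace, below 20% hardly takes part, else lags behind)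

Without exchange, G and D each fall in proportion to themselves and to the same c_X. So, whatever course c_X takes, the logarithm of the fraction of G left, divided by that of D left, stays constant. This constant says how many times faster G goes than D at equal concentration: the selectivity factor s, here 3.11 from the last north reading. Exchange feeds G from the larger D and lifts this ratio, yet the north-east run, with 5.7 mol% of E against 3.8 mol% and 2.5 equiv of X against 3.8 equiv, reads 3.16. The estimate here is therefore that one number is enough and exchange hardly takes part.

The north-east run has the flask's X charge, but 5.7 mol% of E against the flask's 3.8 mol%. Its negative logarithm of the D fraction left, 0.362 at 120 min, carried on at the pace of its last stretch, reaches 0.454 at 3.0 h. That leaves 63.5% of the D charge and, through s, 24.4% of the G charge. This reckoning gives J and Z together 56.0% and excess 34.9%.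

The forecast gives J and Z together 56.5% and excess 35.5%, with exchange that hardly takes part. It reads a selectivity of about 3.1 and concludes “so exchange is negligible”.

The flask gives J and Z together 55.7% and excess 34.6%, and its exchange hardly takes part, getting 3.4% of the way.

    X + G → J (k = 0.0330 L mol⁻¹ min⁻¹)
    X + D → Z (k = 0.0110 L mol⁻¹ min⁻¹)
    G + E ⇌ D + E, rate k3*[E]*[G] forward; the back reaction follows from the equilibrium constant (k = 0.330 L mol⁻¹ min⁻¹)
    X → L (k = 0.00430 min⁻¹)
    2 E ⇌ Q (K = 3700 L mol⁻¹, k = 94.0 L mol⁻¹ min⁻¹)

The rule needs s and the D left. At 3.0 h the flask keeps 62% of its D charge, and s turns that into an excess of 34.1%, against 34.6% simulated. A neighbouring flask with 6.20 equiv of X, other charges and time unchanged, keeps 26% of its D charge, and s gives 14.0%. That flask ends with J at 49.6%, Z at 36.3% and a simulated excess of 15.5%.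

(The numbers in the tables come from a simulation with made-up constants; the scatter is artificial.)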